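The synthesis rests on the C13–C14 bond (squalene numbering). This bond ties the side-chain CH2 to the methine of cyclohexane ring C, which is flanked by the methyl-bearing C15 and quaternary C19. The methine is read as the former vinylic carbon of an E-trisubstituted alkene, so the bond is made sp3–sp2. A one-pot hydroboration and B-alkyl Suzuki–Miyaura coupling joins the finished ring A/B triene 17 to the acyclic bis-epoxy (E)-vinyl iodide 23 with retention of geometry. The precursor therefore has neither ring C nor oxepane ring D. One hydride-terminated, biomimetic epoxide cascade then converts the new alkene and two Shi epoxides into C14, C15, C18 and C19.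

Key step: step 16

Remark: atoms are numbered as in squalene. C3 is the carbinol, C6/C7 the fusion of decalin rings A/B, C8=C9 and C10=C11 the diene, C12–C13 the link, C14–C19 ring C, and O plus C18–C23 oxepane ring D. Commercial geranylacetone is assumed to be the pure E isomer.

Step 1
Reactants: 1 geranyl acetate
Product: 2 (6R)-6,7-epoxygeranyl acetate
Conditions: D-fructose-derived Shi ketone (30 mol%), Oxone (2KHSO5·KHSO4·K2SO4), K2CO3, Bu4NHSO4, aq. Na2B4O7 buffer, MeCN–DMM–H2O, 0 °C
Reagents that add atoms: potassium peroxymonosulfate (active part of Oxone), [K+].[O-]S(=O)(=O)OO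
Why: Shi asymmetric epoxidation, in which the chiral dioxirane reaches the electron-rich terminal trisubstituted alkene through the spiro transition state and sets the later C3 as R, while the alkene next to the acetoxy group is inductively deactivated.

Step 2
Reactants: 2 (6R)-6,7-epoxygeranyl acetate
Product: 3 (6R)-6,7-epoxygeraniol
Conditions: K2CO3 (cat.), MeOH, 0 °C to rt
Reagents that add atoms: none
Why: Base-catalysed transesterification should free the allylic alcohol and leave the trisubstituted epoxide untouched.

Step 3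
Reactants: 3 (6R)-6,7-epoxygeraniol
Product: 5 (6R)-6,7-epoxygeranyl bromide, via epoxygeranyl mesylate 4 (not isolated)
Conditions: MsCl, Et3N, CH2Cl2, −40 °C; then LiBr, THF, 0 °C
Reagents that add atoms: methanesulfonyl chloride, CS(=O)(=O)Cl (only in intermediate 4); lithium bromide, [Li+].[Br-]
Why: Mesylation followed by SN2 displacement with bromide under non-acidic conditions should give the primary allylic bromide without allylic shift or epoxide opening.

Step 4
Reactants: 5 (6R)-6,7-epoxygeranyl bromide; 6 methyl acetoacetate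
Product: 8 methyl (6E,10R)-10,11-epoxy-7,11-dimethyl-3-oxododec-6-enoate, via acetoacetate dianion 7 (not isolated)
Conditions: 6, NaH, THF, 0 °C; n-BuLi, 0 °C; then 5, 0 °C; aq. NH4Cl
Reagents that add atoms: none
Why: Gamma-alkylation of the acetoacetate dianion, whose more basic terminal carbanion (later C9) displaces the allylic bromide by SN2 faster than it can attack the hindered epoxide.

Step 5
Reactants: 8 methyl (6E,10R)-10,11-epoxy-7,11-dimethyl-3-oxododec-6-enoate
Product: 9 methyl 6-hydroxy-5,5,8a-trimethyl-2-oxo-trans-decahydronaphthalene-1-carboxylate (3R,6R,7S,11S in squalene numbering; equatorial OH cis to the angular methyl; equatorial ester)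
Conditions: SnCl4, CH2Cl2, −78 to 0 °C; aq. NaHCO3
Reagents that add atoms: none
Why: Epoxide-initiated cationic polyene bicyclisation with the tin-chelated beta-keto ester enol as carbon terminator, in which chair–chair folding with antiperiplanar addition across the E alkene relays C3 to C7 and C6 (trans-decalin, equatorial OH) and C11 settles with the ester equatorial by enolisation.

Step 6
Reactants: 9 bicyclic hydroxy keto ester
Product: 10 C3 tert-butyldimethylsilyl ether of 9
Conditions: TBSOTf, 2,6-lutidine, CH2Cl2, 0 °C; aq. citric acid work-up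
Reagents that add atoms: tert-butyldimethylsilyl triflate, CC(C)(C)[Si](C)(C)OS(=O)(=O)C(F)(F)F
Why: Silyl ether formation at the hindered equatorial alcohol next to the gem-dimethyl carbon needs the silyl triflate, and any enol silyl ether of the keto ester is hydrolysed on work-up.

Step 7
Reactants: 10 silyl-protected keto ester
Product: 12 methyl 6-(tert-butyldimethylsilyloxy)-5,5,8a-trimethyl-2-oxo-1,2,4a,5,6,7,8,8a-octahydronaphthalene-1-carboxylate (C8=C9 enone), via dilithium dianion 11 (not isolated)
Conditions: LiN(i-Pr)2 (2.05 equiv), THF, −78 to 0 °C; PhS(Cl)=Nt-Bu, −78 °C; aq. NH4Cl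
Reagents that add atoms: none
Why: Mukaiyama dehydrogenation of an enolate, in which the more reactive C9 terminus of the dianion attacks sulfur and the sulfilimine undergoes syn elimination with a C8 hydrogen at low temperature; no other direction of unsaturation is open because C6 is quaternary.

Step 8
Reactants: 12 C8=C9 enone keto ester
Product: 13 dienyl triflate (C10 triflyloxy, C8=C9–C10=C11 diene, C11 methyl ester)
Conditions: NaH, PhNTf2, THF, 0 °C to rt
Reagents that add atoms: N-phenylbis(trifluoromethanesulfonimide), O=S(=O)(N(c1ccccc1)S(=O)(=O)C(F)(F)F)C(F)(F)F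
Why: O-sulfonylation of the stabilised beta-keto ester enolate gives the enol triflate and thereby fixes the ring B diene in its final position.

Step 9
Reactants: 13 dienyl triflate
Product: 14 methyl 6-(tert-butyldimethylsilyloxy)-2,5,5,8a-tetramethyl-4a,5,6,7,8,8a-hexahydronaphthalene-1-carboxylate (3R,6R,7S)
Conditions: MeZnCl, Pd(PPh3)4 (5 mol%), THF, rt to 50 °C
Reagents that add atoms: methylzinc chloride, C[Zn]Cl
Why: Negishi cross-coupling of an activated alkenyl triflate with a methylzinc reagent should install the C10 methyl group without touching the ester or the silyl ether.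

Step 10
Reactants: 14 methyl dienoate
Product: 15 dienyl carbinol (C12 hydroxymethyl on C11)
Conditions: i-Bu2AlH (2.5 equiv), CH2Cl2, −78 °C; aq. potassium sodium tartrate
Reagents that add atoms: none
Why: 1,2-Reduction of a conjugated ester with DIBAL-H gives the allylic alcohol and leaves the diene and silyl ether intact.

Step 11
Reactants: 15 dienyl carbinol
Product: 16 dienal (C12 carbaldehyde on C11)
Conditions: MnO2 (activated, excess), CH2Cl2, rt
Reagents that add atoms: none
Why: Manganese dioxide oxidation is selective for allylic alcohols and stops at the conjugated aldehyde under neutral conditions.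

Step 12
Reactants: 16 dienal
Product: 17 ring A/B triene (vinyl group C12=C13 on C11; 3R,6R,7S; C3 OTBS)
Conditions: Ph3PCH3Br, KOt-Bu, THF, 0 °C; then 16, 0 °C to rt
Reagents that add atoms: methyltriphenylphosphonium bromide, C[P+](c1ccccc1)(c1ccccc1)c1ccccc1.[Br-]
Why: Wittig methylenation with the small unstabilised ylide adds C13 to the hindered, non-enolisable-at-alpha aldehyde, as it does with related trimethylcyclohexadienyl carbaldehydes.

Step 13
Reactants: 18 (E)-geranylacetone
Product: 20 (5E)-6,10-dimethylundeca-5,9-dien-1-yne, via enol phosphate 19 (not isolated)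
Conditions: LiN(i-Pr)2 (1.1 equiv), THF, −78 °C; ClP(O)(OEt)2; then LiN(i-Pr)2 (2.3 equiv), −78 °C to rt; H2O
Reagents that add atoms: diethyl chlorophosphate, CCOP(=O)(Cl)OCC (only in intermediate 19)
Why: Kinetic enolisation at the methyl group, O-phosphorylation and base-induced elimination form the standard conversion of a methyl ketone into a terminal alkyne (C14≡C15).

Step 14
Reactants: 20 dienyne
Product: 22 (1E,5E)-1-iodo-2,6,10-trimethylundeca-1,5,9-triene, via alkenyldimethylalane 21 (not isolated)
Conditions: Me3Al, Cp2ZrCl2 (25 mol%), CH2Cl2, 0 °C to rt; then I2, THF, −30 °C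
Reagents that add atoms: trimethylaluminium, C[Al](C)C; iodine, II
Why: Negishi zirconium-catalysed carboalumination adds methyl and aluminium syn with aluminium on the terminal C14, and iodinolysis with retention gives the E vinyl iodide.

Step 15
Reactants: 22 trienyl iodide
Product: 23 (1E,5R,6R,9R)-5,6:9,10-diepoxy-1-iodo-2,6,10-trimethylundec-1-ene (18R,19R,22R in squalene numbering)
Conditions: D-fructose-derived Shi ketone (60 mol%), Oxone (2KHSO5·KHSO4·K2SO4), K2CO3, Bu4NHSO4, aq. Na2B4O7 buffer, MeCN–DMM–H2O, 0 °C
Reagents that add atoms: potassium peroxymonosulfate (active part of Oxone), [K+].[O-]S(=O)(=O)OO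
Why: Double Shi epoxidation under reagent control sets C18, C19 and the temporary C22 as R, while the iodine-bearing alkene is too electron-poor for the electrophilic dioxirane and is kept for the coupling.

Step 16
Reactants: 17 ring A/B triene; 23 bis-epoxy vinyl iodide
Product: 25 coupled (14E)-bis-epoxide (decalin diene joined through C12–C13 to the C14=C15 alkene; 3R,6R,7S,18R,19R,22R), via B-alkyl-9-BBN 24 (not isolated)
Conditions: 17, 9-BBN-H dimer, THF, rt; then 23, PdCl2(dppf) (5 mol%), AsPh3, Cs2CO3, DMF–THF–H2O, rt
Reagents that add atoms: 9-borabicyclo[3.3.1]nonane, B1C2CCCC1CCC2 (boron residue only in intermediate 24)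
Why: 9-BBN-H adds to the only monosubstituted alkene of 17 and places boron on terminal C13, because the ring diene is di- and tetrasubstituted and shielded by quaternary C6; zerovalent palladium then inserts into the carbon–iodine bond of 23 with retention, the base-activated primary alkylborane transmetalates, and reductive elimination forms C13–C14. The closest known reaction type is the B-alkyl Suzuki–Miyaura coupling of a primary alkyl-9-BBN with an (E)-trisubstituted alkenyl iodide. No ring is closed and no stereocentre is created here; the step fixes the E geometry of C14=C15, kept from 22 because oxidative addition and reductive elimination are stereoretentive, and step 17 translates that geometry into C14 and C15. The step needs selectivity for the carbon–iodine bond over two trisubstituted epoxides and the silyl ether, which mild base at room temperature and the absence of any Lewis acid secure, and it needs reductive elimination to outrun beta-hydride elimination, which the wide-bite-angle dppf ligand together with AsPh3 secures.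

Step 17
Reactants: 25 coupled (14E)-bis-epoxide
Product: 27 tetracyclic C22 alcohol (rings C and D closed; 14S,15S,18R,19R,22R; C3 OTBS), via C22 triethylsilyl ether 26 (not isolated)
Conditions: TESOTf (1.1 equiv), 2,6-di-tert-butyl-4-methylpyridine, Et3SiH (20 equiv), CH2Cl2, −78 °C; then PPTS, MeOH, 0 °C
Reagents that add atoms: triethylsilane, CC[SiH](CC)CC (Et3Si only in intermediate 26; its hydride stays on C15)
Why: Proposed new method: silylation of the terminal epoxide makes C23 electrophilic, the oxygen of the C18–C19 epoxide attacks tertiary C23 (7-endo) to give a bicyclic epoxonium ion, C14 of the E alkene opens it at tertiary C19 with inversion through a chair (6-endo), and the tertiary C15 cation takes hydride from Et3SiH anti to the new C14–C19 bond and opposite the axial C19 methyl, which regenerates the silyl cation; C18 keeps and C19 inverts its Shi configuration, the E geometry places C13 equatorial at C14, and equatorial hydride delivery leaves the C15 methyl axial, as in hydride additions to cyclohexyl sp2 centres with a 3-axial methyl group; the closest known reaction types are silyl-triflate-promoted oxa-/carbacyclisation cascades of 1,5-diepoxides with alkene terminators and the ionic hydrogenation of tertiary cations by silanes, and PPTS in MeOH then removes only the TES ether.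

Step 18
Reactants: 27 tetracyclic C22 alcohol
Product: 28 C22 ketone (oxepan-3-one ring D; C3 OTBS)
Conditions: Dess–Martin periodinane, NaHCO3, CH2Cl2, 0 °C to rt
Reagents that add atoms: none
Why: Dess–Martin oxidation under buffered neutral conditions converts the only free alcohol into the ketone, erases the temporary C22 stereocentre and spares the diene and silyl ether.

Step 19
Reactants: 28 C22 ketone
Product: 29 target CNP0106412.2
Conditions: HF·pyridine, excess pyridine, THF, 0 °C to rt
Reagents that add atoms: none
Why: Fluoride-driven desilylation in pyridine-buffered medium should free the hindered C3 alcohol without isomerising the ring B diene, and the ketone has no epimerisable neighbour.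

Compound list
1 | geranyl acetate, (2E)-3,7-dimethylocta-2,6-dien-1-yl acetate | CC(C)=CCC/C(C)=C/COC(C)=O | starting material
2 | (6R)-6,7-epoxygeranyl acetate | CC1(C)O[C@@H]1CC/C(C)=C/COC(C)=O | intermediate
3 | (6R)-6,7-epoxygeraniol | CC1(C)O[C@@H]1CC/C(C)=C/CO | intermediate
4 | (6R)-6,7-epoxygeranyl mesylate (not isolated) | CC1(C)O[C@@H]1CC/C(C)=C/COS(C)(=O)=O | intermediate
5 | (6R)-6,7-epoxygeranyl bromide | CC1(C)O[C@@H]1CC/C(C)=C/CBr | intermediate
6 | methyl acetoacetate | CC(=O)CC(=O)OC | starting material
7 | sodium lithium dianion of methyl acetoacetate (not isolated) | [Na+].[Li+].C=C([O-])C=C([O-])OC | intermediate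
8 | methyl (6E,10R)-10,11-epoxy-7,11-dimethyl-3-oxododec-6-enoate | CC1(C)O[C@@H]1CC/C(C)=C/CCC(=O)CC(=O)OC | intermediate
9 | methyl 6-hydroxy-5,5,8a-trimethyl-2-oxo-trans-decahydronaphthalene-1-carboxylate (3R,6R,7S,11S) | O=C1[C@@H](C(=O)OC)[C@]2(C)CC[C@@H](O)C(C)(C)[C@H]2CC1 | intermediate
10 | C3 TBS ether of 9 | O=C1[C@@H](C(=O)OC)[C@]2(C)CC[C@@H](O[Si](C)(C)C(C)(C)C)C(C)(C)[C@H]2CC1 | intermediate
11 | dilithium dianion of 10, deprotonated at C11 and C9 (not isolated) | [Li+].[Li+].[O-]C1C(=C([O-])OC)[C@]2(C)CC[C@@H](O[Si](C)(C)C(C)(C)C)C(C)(C)[C@H]2CC=1 | intermediate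
12 | C8=C9 enone keto ester | O=C1[C@@H](C(=O)OC)[C@]2(C)CC[C@@H](O[Si](C)(C)C(C)(C)C)C(C)(C)[C@H]2C=C1 | intermediate
13 | dienyl triflate (C10 OTf, C11 CO2Me) | O=S(=O)(OC1=C(C(=O)OC)[C@]2(C)CC[C@@H](O[Si](C)(C)C(C)(C)C)C(C)(C)[C@H]2C=C1)C(F)(F)F | intermediate
14 | methyl dienoate (C10 methyl, C11 CO2Me) | CC1=C(C(=O)OC)[C@]2(C)CC[C@@H](O[Si](C)(C)C(C)(C)C)C(C)(C)[C@H]2C=C1 | intermediate
15 | dienyl carbinol (C11 CH2OH) | CC1=C(CO)[C@]2(C)CC[C@@H](O[Si](C)(C)C(C)(C)C)C(C)(C)[C@H]2C=C1 | intermediate
16 | dienal (C11 CHO) | CC1=C(C=O)[C@]2(C)CC[C@@H](O[Si](C)(C)C(C)(C)C)C(C)(C)[C@H]2C=C1 | intermediate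
17 | ring A/B triene (C11 vinyl) | CC1=C(C=C)[C@]2(C)CC[C@@H](O[Si](C)(C)C(C)(C)C)C(C)(C)[C@H]2C=C1 | intermediate
18 | (E)-geranylacetone, (5E)-6,10-dimethylundeca-5,9-dien-2-one | CC(C)=CCC/C(C)=C/CCC(C)=O | starting material
19 | diethyl (5E)-6,10-dimethylundeca-1,5,9-trien-2-yl phosphate (not isolated) | C=C(CC/C=C(\C)CCC=C(C)C)OP(=O)(OCC)OCC | intermediate
20 | (5E)-6,10-dimethylundeca-5,9-dien-1-yne | C#CCC/C=C(\C)CCC=C(C)C | intermediate
21 | (1E,5E)-(2,6,10-trimethylundeca-1,5,9-trienyl)dimethylalane (not isolated) | C[Al](C)/C=C(\C)CC/C=C(\C)CCC=C(C)C | intermediate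
22 | (1E,5E)-1-iodo-2,6,10-trimethylundeca-1,5,9-triene | I/C=C(\C)CC/C=C(\C)CCC=C(C)C | intermediate
23 | (1E,5R,6R,9R)-5,6:9,10-diepoxy-1-iodo-2,6,10-trimethylundec-1-ene | I/C=C(\C)CC[C@H]1O[C@]1(C)CC[C@H]1OC1(C)C | intermediate
24 | B-[2-(decalin dienyl)ethyl]-9-BBN, boron on C13 (not isolated) | CC1=C(CCB3C4CCCC3CCC4)[C@]2(C)CC[C@@H](O[Si](C)(C)C(C)(C)C)C(C)(C)[C@H]2C=C1 | intermediate
25 | coupled (14E)-bis-epoxide | CC1=C(CC/C=C(\C)CC[C@H]3O[C@]3(C)CC[C@H]3OC3(C)C)[C@]2(C)CC[C@@H](O[Si](C)(C)C(C)(C)C)C(C)(C)[C@H]2C=C1 | intermediate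
26 | tetracyclic C22 triethylsilyl ether (not isolated) | CC1=C(CC[C@H]2[C@@H](C)CC[C@H]3OC(C)(C)[C@H](O[Si](CC)(CC)CC)CC[C@@]32C)[C@]2(C)CC[C@@H](O[Si](C)(C)C(C)(C)C)C(C)(C)[C@H]2C=C1 | intermediate
27 | tetracyclic C22 alcohol | CC1=C(CC[C@H]2[C@@H](C)CC[C@H]3OC(C)(C)[C@H](O)CC[C@@]32C)[C@]2(C)CC[C@@H](O[Si](C)(C)C(C)(C)C)C(C)(C)[C@H]2C=C1 | intermediate
28 | C22 ketone, C3 TBS ether of the target | CC1=C(CC[C@H]2[C@@H](C)CC[C@H]3OC(C)(C)C(=O)CC[C@@]32C)[C@]2(C)CC[C@@H](O[Si](C)(C)C(C)(C)C)C(C)(C)[C@H]2C=C1 | intermediate
29 | CNP0106412.2 (3R,6R,7S,14S,15S,18R,19R) | CC1=C(CC[C@H]2[C@@H](C)CC[C@H]3OC(C)(C)C(=O)CC[C@@]32C)[C@]2(C)CC[C@@H](O)C(C)(C)[C@H]2C=C1 | target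

Total step count: 19. Longest linear sequence: 16 steps (steps 1–12 and 16–19).

Steps most likely to fail

1. Step 17 (Proposed new method).
- What may go wrong: proton loss from the C15 cation, or its capture by the ring B diene, may outrun hydride transfer. Hydride may also open the silylated terminal epoxide before the oxepane closes.
- Fallback: it uses known chemistry (allylsilane termination, then a separate reduction), sets out from 20 and comes back at 27. Syn silylmethyl-cupration of 20 (Me3SiCH2MgCl, CuBr·SMe2) and iodinolysis give the (Z)-iodo allylsilane F1. Shi epoxidation gives its bis-epoxide F2. The coupling of step 16 with 17 gives the allylsilane polyene F3. Catalytic TMSOTf then runs the same cascade, but the beta-silyl cation collapses at once; this moves the Me3Si group to the C22 oxygen and leaves the exocyclic C15 methylene compound F4. 9-BBN-H adds to this 1,1-disubstituted alkene from the face opposite the axial C19 methyl and spares the hindered conjugated diene, giving the primary borane F5. Radical protodeboronation with 4-tert-butylcatechol gives the C22 trimethylsilyl ether F6, and K2CO3 in MeOH returns to 27.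

2. Step 16.
- What may go wrong: hydroboration may spill over to the ring diene. Slow transmetalation may also leave time for protodeboronation, beta-hydride elimination or base-induced epoxide opening.
- Fallback: it sets out from 17 and comes back at 25. Hydroboration with 9-BBN-H followed by NaBO3 oxidation allows purification at the stage of the primary alcohol F7. An Appel reaction (I2, PPh3, imidazole) gives the primary iodide F8. LiCl-assisted zinc insertion gives the alkylzinc iodide F9. A base-free, anhydrous Negishi coupling with 23 (PdCl2(dppf), THF–DMA) then forms the same C13–C14 bond.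

3. Step 7.
- What may go wrong: excess amide base may also remove the C7 hydrogen of the product enolate and erode the trans ring fusion, or sulfur transfer may take place at C11.
- Fallback: it sets out from 10 and comes back at 12. Double silylation (TMSCl, Et3N; then LiN(i-Pr)2, TMSCl) gives the bis(trimethylsilyl) dienol ether F10. A Saegusa–Ito oxidation with Pd(OAc)2 in MeCN dehydrosilylates the C9=C10 enol ether to the C8=C9 enone, and the silyl ketene acetal is hydrolysed on work-up.

Further compounds
F1 | step 17 | (1Z,5E)-1-iodo-6,10-dimethyl-2-(trimethylsilylmethyl)undeca-1,5,9-triene | C[Si](C)(C)C/C(=C\I)CC/C=C(\C)CCC=C(C)C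
F2 | step 17 | (18R,19R,22R)-bis-epoxide of F1 | C[Si](C)(C)C/C(=C\I)CC[C@H]1O[C@]1(C)CC[C@H]1OC1(C)C
F3 | step 17 | coupled allylsilane bis-epoxide (C13 cis to CH2SiMe3) | CC1=C(CC/C=C(\C[Si](C)(C)C)CC[C@H]3O[C@]3(C)CC[C@H]3OC3(C)C)[C@]2(C)CC[C@@H](O[Si](C)(C)C(C)(C)C)C(C)(C)[C@H]2C=C1
F4 | step 17 | tetracyclic C15 exocyclic methylene compound, C22 OTMS | CC1=C(CC[C@H]2C(=C)CC[C@H]3OC(C)(C)[C@H](O[Si](C)(C)C)CC[C@@]32C)[C@]2(C)CC[C@@H](O[Si](C)(C)C(C)(C)C)C(C)(C)[C@H]2C=C1
F5 | step 17 | 9-BBN adduct of F4 (axial CH2–boron on C15) | CC1=C(CC[C@H]2[C@@H](CB4C5CCCC4CCC5)CC[C@H]3OC(C)(C)[C@H](O[Si](C)(C)C)CC[C@@]32C)[C@]2(C)CC[C@@H](O[Si](C)(C)C(C)(C)C)C(C)(C)[C@H]2C=C1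
F6 | step 17 | tetracyclic C22 trimethylsilyl ether (axial C15 methyl) | CC1=C(CC[C@H]2[C@@H](C)CC[C@H]3OC(C)(C)[C@H](O[Si](C)(C)C)CC[C@@]32C)[C@]2(C)CC[C@@H](O[Si](C)(C)C(C)(C)C)C(C)(C)[C@H]2C=C1
F7 | step 16 | primary alcohol (C13 OH) | CC1=C(CCO)[C@]2(C)CC[C@@H](O[Si](C)(C)C(C)(C)C)C(C)(C)[C@H]2C=C1
F8 | step 16 | primary iodide (C13 iodide) | CC1=C(CCI)[C@]2(C)CC[C@@H](O[Si](C)(C)C(C)(C)C)C(C)(C)[C@H]2C=C1
F9 | step 16 | alkylzinc iodide (zinc on C13) | CC1=C(CC[Zn]I)[C@]2(C)CC[C@@H](O[Si](C)(C)C(C)(C)C)C(C)(C)[C@H]2C=C1
F10 | step 7 | bis(trimethylsilyl) dienol ether of 10 | C[Si](C)(C)OC1C(=C(OC)O[Si](C)(C)C)[C@]2(C)CC[C@@H](O[Si](C)(C)C(C)(C)C)C(C)(C)[C@H]2CC=1
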